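**Strategy.** Both flavan units are 2-aryl benzopyrans in which ring A is a resorcinol unit bonded to O1 at C8a, so one intermediate, an (S)-flav-3-ene, serves both halves. It is made by closing the pyran ring at the O1–C8a aryl ether bond: copper-catalysed intramolecular O-arylation of a (Z)-1,3-diarylallyl alcohol whose ring A carries bromine at the future C8a. The ring closure leaves the C3=C4 alkene. Dihydroxylation anti to the C2 aryl group gives the 3,4-cis-diol of the lower unit; epoxidation of a second portion and opening at C4 by C6 of the protected lower unit forges the 4→6 bond with 3,4-trans geometry.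

Key step: step 5

Assumption 1: the descriptors are read as upper unit 2α-aryl, 3β-OH, 4α-aryl (2,3-trans-3,4-trans) and lower unit 2α-aryl, 3β-OH, 4β-OH (2,3-trans-3,4-cis).
Assumption 2: (S,S)-ProPhenol is taken to deliver the alkynyl group to the Si face of the aryl aldehyde; should the ligand show the opposite sense, its (R,R) enantiomer is used.

Step 1
Reactants: 1 2-bromo-4-hydroxybenzaldehyde
Product: 2 4-(benzyloxy)-2-bromobenzaldehyde
Conditions: BnBr, K2CO3, DMF, rt
Reagents that add atoms: benzyl bromide BrCc1ccccc1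
Why: Williamson ether synthesis on the acidic para-formyl phenol protects the future C7 oxygen as a benzyl ether that lasts to the final hydrogenolysis.

Step 2
Reactants: 2 4-(benzyloxy)-2-bromobenzaldehyde
Product: 3 4-(benzyloxy)-2-bromo-1-ethynylbenzene
Conditions: dimethyl (1-diazo-2-oxopropyl)phosphonate, K2CO3, MeOH, 0 °C to rt
Reagents that add atoms: dimethyl (1-diazo-2-oxopropyl)phosphonate CC(=O)C(=[N+]=[N-])P(=O)(OC)OC
Why: Ohira–Bestmann homologation converts the aryl aldehyde into the terminal alkyne under mild carbonate conditions that leave the aryl bromide and the benzyl ether alone.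

Step 3
Reactants: 3 4-(benzyloxy)-2-bromo-1-ethynylbenzene (1.5 equiv); 4 3,4-bis(benzyloxy)benzaldehyde
Product: 5 (R)-1-[3,4-bis(benzyloxy)phenyl]-3-[4-(benzyloxy)-2-bromophenyl]prop-2-yn-1-ol
Conditions: ZnMe2, (S,S)-ProPhenol (10 mol%), Ph3P=O (20 mol%), toluene, 0 °C to rt
Reagents that add atoms: none
Why: Catalytic enantioselective alkynylzinc addition to an aldehyde, in which the chiral dinuclear zinc–ProPhenol pocket delivers the alkynyl group to the Si face of 4 and so sets the carbinol carbon that becomes C2 of both flavan units.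

Step 4
Reactants: 5 (R)-propargylic alcohol
Product: 6 (S,Z)-1-[3,4-bis(benzyloxy)phenyl]-3-[4-(benzyloxy)-2-bromophenyl]prop-2-en-1-ol
Conditions: H2 (1 atm), Lindlar catalyst (Pd/CaCO3, Pb(OAc)2-poisoned), quinoline, EtOAc, rt
Reagents that add atoms: none
Why: Lindlar semihydrogenation adds H2 syn to the alkyne to give the (Z)-alkene that brings the hydroxyl group next to the C–Br carbon, while the aryl bromide, the benzyl ethers and the carbinol stereocenter are untouched (the descriptor changes from R to S only through the ranking of the substituents).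

Step 5
Reactants: 6 (S,Z)-allylic alcohol
Product: 7 (S)-7-(benzyloxy)-2-[3,4-bis(benzyloxy)phenyl]-2H-chromene (tri-O-benzyl flav-3-ene)
Conditions: CuI (10 mol%), 3,4,7,8-tetramethyl-1,10-phenanthroline (20 mol%), Cs2CO3, toluene, 80 °C, dark
Reagents that add atoms: none
Why: Intramolecular Ullmann-type C–O coupling (copper-catalysed aryl halide etherification, the reaction type used to close chroman and benzopyran rings): the caesium alkoxide of 6 binds monovalent copper, the C8a–Br bond adds oxidatively to give an aryl alkoxide of trivalent copper, and reductive elimination forms the O1–C8a bond. The six-membered pyran ring (ring C) closes in a 6-exo fashion at the sp2 carbon C8a, the breaking C–Br bond lying outside the new ring, and only the (Z)-alkene geometry from step 4 lets the oxygen reach C8a. No stereocenter is created, and C2 keeps its configuration because none of its bonds is broken, the oxygen that becomes O1 being already attached to it. The step needs chemoselectivity for C–O coupling over redox isomerisation of the allylic alkoxide and over hydrodebromination, which the weak carbonate base, the copper catalyst (no beta-hydride elimination of the kind palladium alkoxides show) and the cis-locked tether should secure; there is no regiochemical issue because 6 has one hydroxyl group and one C–Br bond. The product is kept in the dark and below 90 °C so that electrocyclic opening of the 2H-chromene cannot erode the C2 configuration.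

Step 6
Reactants: 7 (S)-tri-O-benzyl flav-3-ene
Product: 8 (2R,3S,4S)-7-(benzyloxy)-2-[3,4-bis(benzyloxy)phenyl]chromane-3,4-diol (2,3-trans-3,4-cis)
Conditions: OsO4 (2 mol%), NMO, acetone/H2O, 0 °C to rt
Reagents that add atoms: osmium tetroxide (catalytic oxygen carrier) O=[Os](=O)(=O)=O; N-methylmorpholine N-oxide C[N+]1([O-])CCOCC1; water O
Why: Catalytic OsO4/NMO syn-dihydroxylation adds both oxygens to the face of the electron-rich C3=C4 alkene opposite to the C2 aryl group, which sets C3 (S) and C4 (S) of the lower unit as the 3β,4β-diol.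

Step 7
Reactants: 8 (2R,3S,4S)-diol
Product: 9 cyclic 3,4-carbonate of 8 (cis-fused; 2α-aryl, 3β,4β-oxygens; CIP 2R,3R,4S, spatial arrangement as in 8)
Conditions: 1,1'-carbonyldiimidazole, CH2Cl2, rt
Reagents that add atoms: 1,1'-carbonyldiimidazole O=C(n1ccnc1)n1ccnc1
Why: Carbonylation of the cis-1,2-diol gives the five-membered cyclic carbonate, which makes both oxygens non-nucleophilic and the benzylic C4–O bond electron-poor so that it does not ionise in step 8, and which is later removed by mild base.

Step 8
Reactants: 7 (S)-tri-O-benzyl flav-3-ene (1 equiv); 9 lower-unit cyclic carbonate (3 equiv, excess recovered)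
Product: 11 hexa-O-benzyl 3,4-carbonate derivative of the target (upper unit 2α-aryl, 3β-OH, 4α-linked; lower unit as in 9), via flav-3-ene 3β,4β-epoxide 10 (not isolated)
Conditions: DMDO (acetone), CH2Cl2, −40 °C; volatiles removed cold; then 9, BF3·OEt2 (0.2 equiv), CH2Cl2, −78 °C
Reagents that add atoms: dimethyldioxirane CC1(C)OO1
Why: Dioxirane epoxidation anti to the C2 aryl group gives the labile para-alkoxybenzylic epoxide, and its Lewis-acid-assisted Friedel–Crafts opening at C4 by C6 of 9 (para to O1, ortho to the benzyloxy group and less hindered than C8) occurs with inversion, so that upper C3 (from the epoxide oxygen) and upper C4 (4α-aryl, 3,4-trans) are both fixed, in analogy to flavan-4-yl cation couplings and glycal epoxide couplings.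

Step 9
Reactants: 11 hexa-O-benzyl dimer carbonate
Product: 12 hexa-O-benzyl derivative of the target (upper 3-OH, lower 3-OH and 4-OH free)
Conditions: K2CO3 (cat.), MeOH/THF, 0 °C to rt
Reagents that add atoms: none
Why: Base-catalysed transesterification with methanol cleaves the cyclic carbonate to the cis-diol without acid, so the benzylic C4–OH and the interflavan bond are not ionised and the benzyl ethers stay.

Step 10
Reactants: 12 hexa-O-benzyl dimer
Product: 13 (2R,3S,4S)-2-(3,4-dihydroxyphenyl)-6-[(2R,3S,4R)-2-(3,4-dihydroxyphenyl)-3,7-dihydroxychroman-4-yl]chromane-3,4,7-triol (CNP0280090.4)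
Conditions: H2 (1 atm), Pd(OH)2/C, EtOAc/MeOH, rt, stopped at complete debenzylation
Reagents that add atoms: none
Why: Catalytic hydrogenolysis should cleave the six aryl benzyl ethers much faster than the secondary benzylic C4–OH or the C2–O1 bonds under neutral conditions at ambient pressure, as is usual for benzyl-protected flavan-3-ols, and no stereocenter is touched.

**Compound list**

1 | 2-bromo-4-hydroxybenzaldehyde | O=Cc1ccc(O)cc1Br | starting material
2 | 4-(benzyloxy)-2-bromobenzaldehyde | O=Cc1ccc(OCc2ccccc2)cc1Br | intermediate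
3 | 4-(benzyloxy)-2-bromo-1-ethynylbenzene | C#Cc1ccc(OCc2ccccc2)cc1Br | intermediate
4 | 3,4-bis(benzyloxy)benzaldehyde | O=Cc1ccc(OCc2ccccc2)c(OCc2ccccc2)c1 | starting material
5 | (R)-1-[3,4-bis(benzyloxy)phenyl]-3-[4-(benzyloxy)-2-bromophenyl]prop-2-yn-1-ol | O[C@H](c1ccc(OCc2ccccc2)c(OCc2ccccc2)c1)C#Cc1ccc(OCc2ccccc2)cc1Br | intermediate
6 | (S,Z)-1-[3,4-bis(benzyloxy)phenyl]-3-[4-(benzyloxy)-2-bromophenyl]prop-2-en-1-ol | O[C@H](c1ccc(OCc2ccccc2)c(OCc2ccccc2)c1)/C=C\c1ccc(OCc2ccccc2)cc1Br | intermediate
7 | (S)-7-(benzyloxy)-2-[3,4-bis(benzyloxy)phenyl]-2H-chromene | c1cc2c(cc1OCc1ccccc1)O[C@H](c1ccc(OCc3ccccc3)c(OCc3ccccc3)c1)C=C2 | intermediate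
8 | (2R,3S,4S)-7-(benzyloxy)-2-[3,4-bis(benzyloxy)phenyl]chromane-3,4-diol | c1cc2c(cc1OCc1ccccc1)O[C@H](c1ccc(OCc3ccccc3)c(OCc3ccccc3)c1)[C@@H](O)[C@H]2O | intermediate
9 | cyclic 3,4-carbonate of 8 (cis-fused, 2α-aryl, 3β,4β-oxygens) | c1cc2c(cc1OCc1ccccc1)O[C@H](c1ccc(OCc3ccccc3)c(OCc3ccccc3)c1)[C@H]3OC(=O)O[C@@H]23 | intermediate
10 | 3β,4β-epoxide of 7 (anti to the 2α-aryl group) | c1cc2c(cc1OCc1ccccc1)O[C@H](c1ccc(OCc3ccccc3)c(OCc3ccccc3)c1)[C@H]3O[C@@H]23 | intermediate
11 | hexa-O-benzyl 3,4-carbonate derivative of the target | c1ccccc1COc1ccc2c(c1)O[C@H](c1ccc(OCc3ccccc3)c(OCc3ccccc3)c1)[C@@H](O)[C@@H]2c1cc2c(cc1OCc1ccccc1)O[C@H](c1ccc(OCc3ccccc3)c(OCc3ccccc3)c1)[C@H]3OC(=O)O[C@@H]23 | intermediate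
12 | hexa-O-benzyl derivative of the target | c1ccccc1COc1ccc2c(c1)O[C@H](c1ccc(OCc3ccccc3)c(OCc3ccccc3)c1)[C@@H](O)[C@@H]2c1cc2c(cc1OCc1ccccc1)O[C@H](c1ccc(OCc3ccccc3)c(OCc3ccccc3)c1)[C@@H](O)[C@H]2O | intermediate
13 | (2R,3S,4S)-2-(3,4-dihydroxyphenyl)-6-[(2R,3S,4R)-2-(3,4-dihydroxyphenyl)-3,7-dihydroxychroman-4-yl]chromane-3,4,7-triol | Oc1ccc2c(c1)O[C@H](c1ccc(O)c(O)c1)[C@@H](O)[C@@H]2c1cc2c(cc1O)O[C@H](c1ccc(O)c(O)c1)[C@@H](O)[C@H]2O | target

**Step count.** Total: 10 steps. Longest linear sequence: 10 steps (1 → 2 → 3 → 5 → 6 → 7 → 8 → 9 → 11 → 12 → 13); compound 7 is used twice, in steps 6 and 8.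

**Steps most likely to fail**

Step 5. The allylic alkoxide may isomerise under base to the saturated ketone, or the hindered carbinol may couple too slowly so that hydrodebromination takes over. The fallback closes the same O1–C8a bond on a saturated, protected substrate. It sets out from 6, which is silylated (TBSCl, imidazole) to the tert-butyldimethylsilyl ether F1. Dihydroxylation with OsO4/NMO of the (Z)-alkene, anti to the allylic silyloxy group as usual for acyclic allylic ethers, gives the all-anti silyloxy diol F2. 2,2-Dimethoxypropane with PPTS gives the cis-acetonide F3, and TBAF frees the C2 hydroxyl to give the alcohol F4. Copper-catalysed O-arylation as in step 5 (no allylic system left to isomerise) then gives the 3,4-O-isopropylidene flavan-3,4-diol F5, and mild hydrolysis (aqueous AcOH) comes back to the route at 8. In that case no flav-3-ene is at hand, and the electrophile for the coupling is taken from 8 as in the fallback for step 8.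

Step 8. The epoxide may open or rearrange before it meets the nucleophile, attack may occur at C8 of the lower unit, or the electrophile may condense with itself. The fallback sets out from 8 (a second portion), which is acetylated (Ac2O, pyridine, DMAP) to the 3,4-di-O-acetate F6. BF3·OEt2 at −78 °C ionises the C4 acetate with participation of the 3β-acetoxy group (a dioxolenium ion on the β face), so that C6 of 9 (excess) attacks from the α face and gives the 3-O-acetyl dimer carbonate F7. Methanolysis under the conditions of step 9 removes acetate and carbonate together and comes back to the route at 12.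

Step 10. Hydrogenolysis may go on to remove the benzylic C4–OH of the lower unit, or the free flavan-3,4-diol may condense with itself on the catalyst. The fallback sets out from 11, in which the carbonate still masks that position, and uses a non-reductive debenzylation. BCl3 with pentamethylbenzene as cation scavenger (CH2Cl2, −78 °C) gives the hexaphenol carbonate F8. Brief treatment with K2CO3 in MeOH under argon, then neutralisation, removes the carbonate and comes back to the route at 13.

**Further compounds**

F1 | step 5 | tert-butyldimethylsilyl ether of 6 | CC(C)(C)[Si](C)(C)O[C@H](c1ccc(OCc2ccccc2)c(OCc2ccccc2)c1)/C=C\c1ccc(OCc2ccccc2)cc1Br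
F2 | step 5 | all-anti diol from syn-dihydroxylation of F1 (silyloxy at C2, hydroxyls at C3 and C4, flavan numbering) | CC(C)(C)[Si](C)(C)O[C@H](c1ccc(OCc2ccccc2)c(OCc2ccccc2)c1)[C@@H](O)[C@@H](O)c1ccc(OCc2ccccc2)cc1Br
F3 | step 5 | cis-acetonide of F2 | CC(C)(C)[Si](C)(C)O[C@H](c1ccc(OCc2ccccc2)c(OCc2ccccc2)c1)[C@H]1OC(C)(C)O[C@H]1c1ccc(OCc2ccccc2)cc1Br
F4 | step 5 | free C2 alcohol from desilylation of F3 | O[C@H](c1ccc(OCc2ccccc2)c(OCc2ccccc2)c1)[C@H]1OC(C)(C)O[C@H]1c1ccc(OCc2ccccc2)cc1Br
F5 | step 5 | 3,4-O-isopropylidene derivative of 8 | c1cc2c(cc1OCc1ccccc1)O[C@H](c1ccc(OCc3ccccc3)c(OCc3ccccc3)c1)[C@H]3OC(C)(C)O[C@@H]23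
F6 | step 8 | 3,4-di-O-acetate of 8 | c1cc2c(cc1OCc1ccccc1)O[C@H](c1ccc(OCc3ccccc3)c(OCc3ccccc3)c1)[C@@H](OC(C)=O)[C@H]2OC(C)=O
F7 | step 8 | 3-O-acetate (upper unit) of 11 | c1ccccc1COc1ccc2c(c1)O[C@H](c1ccc(OCc3ccccc3)c(OCc3ccccc3)c1)[C@@H](OC(C)=O)[C@@H]2c1cc2c(cc1OCc1ccccc1)O[C@H](c1ccc(OCc3ccccc3)c(OCc3ccccc3)c1)[C@H]3OC(=O)O[C@@H]23
F8 | step 10 | lower-unit 3,4-carbonate of 13 (all phenols free) | Oc1ccc2c(c1)O[C@H](c1ccc(O)c(O)c1)[C@@H](O)[C@@H]2c1cc2c(cc1O)O[C@H](c1ccc(O)c(O)c1)[C@H]3OC(=O)O[C@@H]23
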